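A small charge of L, [L] = 5.0 mM against [D] = 0.10 M, turns D into G in this flask, and each pair of readings of G and D sums close to the charge.

| setting | green | flask |
|---|---|---|
| D | 0.10 M | 0.10 M |
| L | 5 mM | 5.0 mM |
| remark | the very flask that is asked about, followed so far |  |
| time |  | 12 h |

- green (time / h: G / %, D / %): 0.833: 4.5, 95.3; 1.33: 7.6, 93.1; 2.00: 8.2, 92.5; 4.00: 12.1, 86.0; 6.00: 14.1, 84.2; 10.0: 18.1, 82.1

(each reading ± 1 percentage point)

- G that was removed still counts
- additions bring no volume worth counting

- delta: at 12 h take out 90% of the G then present, then wait 12 h
- alpha: at 12 h add L, 100% of the amount charged, then wait 12 h
- eta: at 12 h add D, 50.0% of the amount charged, then wait 12 h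
- beta: change nothing and wait 12 h more

- G, in percent of the D first charged, at 12 h
- the option that brings most further G ("none" if no option brings more than 2 percentage points) (delta / alpha / eta / beta / none)
- G present, with what was taken out counted in, in percent of the D first charged, after delta
- G present, with what was taken out counted in, in percent of the D first charged, after alpha

Turn the question round: for more L to bring over 2 percentage points, G at 12 h must still stand that far below its ceiling. At 10.0 h the readings give G over G plus D as 18.1%. Take this reading as the equilibrium share, the part of the pool standing as G once forward and back steps balance; it carries a scatter of about 1 point, and G may still have been rising at 10.0 h. Between the readings, G passed half of that value at about 2.44 h, and with the approach counted as first-order at that half-time, 12 h is about 4.93 half-times. The opposite outcome needs fewer than 3.18, and this flask stands beyond that.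

The gap is then 3.29% of the share, which puts G near 17.5% at 12 h. This reckoning assumes a ceiling rather than dying L. On that assumption, which is thermodynamic control, added L moves the approach and leaves the ceiling, so alpha is reckoned to end near 18.1%. Delta takes out 90% of G, and the remaining pool is reckoned to refill to the same share, for a total of 30.9%. Eta, with a pool raised by 50.0% of the charge, is reckoned to end near 27.1%, so delta is the choice. The forecast differs, with 19.7% now, 35.5% after delta and 33% after alpha, though it also chose delta, reading “strong product inhibition”.

The flask gives 17.8% at 12 h, 31.1% after delta and 18.4% after alpha, and delta brings most, 13 points. Alpha adds 0.58 points, while plain waiting adds 0.76 points. The share applies once more to eta: a pool raised by 50.0% gives 27.2%, and the flask gives 27.3%.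

    D + L ⇌ E (K = 3.80 M⁻¹, k = 0.310 M⁻¹ min⁻¹)
    E ⇌ L + G (K = 0.0610 M, k = 0.170 min⁻¹)

The neighbour charged with 0.040 M of D has the same L. Held to the same share and the same half-time, the reckoning gives about 18.1% of its own charge as G, and that neighbour reaches 18.0% of its own charge at 12 h.

The runs are simulated for substances that don't exist; the scatter is artificial.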